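## Structural features

The target is a cis-fused decalin sesquiterpenoid of the eremophilane type. Ring A (C1, C2, C3, C4, C9, C10) and ring B (C4, C5, C6, C7, C8, C9) share the C4–C9 bond, and H-4 and the C9 methyl lie on the same face. Five stereocentres are contiguous, C1(O-acyl)–C10(CH3)–C9(CH3, quaternary)–C4(H)–C5(OH): the two methyls are cis, the C1 oxygen is trans to the C10 methyl, and the C5 hydroxyl is on the face of H-4. Ring B holds an α-ketol (C5–OH, C6=O) whose ketone is conjugated to a tetrasubstituted exocyclic alkene C7=C11 with the C12 hydroxymethyl cis to the carbonyl; C1 is esterified with (2E,4E,6E)-5-methyldodeca-2,4,6-trienoic acid. The fragile parts are the (Z)-γ-hydroxy enone (acid closes it to a hemiketal and dehydrates it to a 3-methylfuran; base can move the double bond into the ring), the epimerisable C5, and the trienoate, which rules out hydride, strong base and hydrogenation after acylation. The real difficulties are the cis-dimethyl pair at C9/C10 beside the ring fusion, the geometry of the tetrasubstituted alkene, and telling three hydroxyls apart at the end. In the cis-decalin conformer with the C9 methyl axial on ring A, the C1 oxygen, the C10 methyl and the C5 hydroxyl are all equatorial, so the natural C5 configuration is the thermodynamic one once C1 and C10 are set. The key step exploits the cis C4–H/C9–CH3 junction flanked by oxygen at C5 and C6 and by C8, which can carry a removable carbonyl: this is the imprint of a Diels–Alder reaction across the methyl-bearing double bond of 2-methoxy-5-methyl-1,4-benzoquinone, the diene supplying C10, C1 (with its oxygen), C2 and C3.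

## Logic of the disconnections

29 ⇒ 28. Only the O–Si bond at C5 is cut. The C5 hydroxyl must stay masked until the furan is opened, because a free carbinol beside the furan would trap the unveiled C12 aldehyde as a pyranone hemiacetal (Achmatowicz manifold). The gain is a last step that touches no carbon; the demand is a near-neutral fluoride source.

28 ⇒ 25. The C6 carbonyl oxygen and the C12 carbinol are reconnected as one ring oxygen (O–C6 and O–C12 of a 3-methylfuran). The ring fixes C12 cis to the C6 oxygen with no olefin-geometry problem and hides the sensitive enone until the end. A lactone lock would also fix the geometry, but it needs a hydride reduction to a diol and then oxidation of the secondary allylic alcohol beside the primary one, which is not selective without extra protection. The demand is that singlet oxygen choose the furan over the trienoate and hydride choose the aldehyde over the C6 ketone.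

25 ⇒ 19 + 24. The C1–O acyl bond is cut. This is convergent, and 19 has a single free hydroxyl, so no site selectivity is needed. The demand is an esterification mild enough to leave the triene geometry alone.

24 ⇒ 23 ⇒ 22 ⇒ 21 ⇒ 20. The C2=C3 and C4=C5 double bonds of the acid are cut by two phosphonate olefinations. 20 supplies C5–C12 and the branch methyl. The demand is (E) selectivity at the trisubstituted alkene.

19 ⇒ 15 + 16. The C7–C11 bond and the furan O–C6 bond are cut (aldol, then cyclodehydration). 16 brings C11, C12 and C13 with C12 already at the alcohol level, so no redox change is needed there. The demand is an enolate formed at C7 and not at C5.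

15 ⇒ 13 (through 14). No skeletal bond is cut; the C7=C8 bond is saturated and C5 is inverted. Hydride reaches the C5 carbonyl of 4 only from the convex face, which gives the 5β epimer. That β-silyloxy group is used as a conformational anchor for the ring A steps and is then equilibrated. The demand is that thermodynamics favour 5α, which they should once C1 and C10 carry equatorial substituents.

13 ⇒ 10 (through 11 and 12). The C1 carbinol comes from the ketone, and the C6 ketone/C7=C8 pair is the transposed form of the C8 carbonyl/C6 enol ether; the C8 oxygen of the quinone leaves here. The demand is face selectivity at C1.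

10 ⇒ 9 ⇒ 7 (through 8). The C10–CH3 bond is cut. A methyl carried by the diene would end trans to the C9 methyl under the endo rule, so it is added afterwards by alkylation from the convex face. The demand is an enolate formed only toward C10, which the C2=C3 unsaturation of 7 guarantees.

7 ⇒ 6 ⇒ 5 ⇒ 4. These are the retro-dehydrogenation of C2–C3, the O–Si bond at C5 and the C5–H bond. The enol ether of 4 lies at C1=C2, so its enolate would react at C2; oxidising it to the enone turns this into the regiocontrol element for C10.

4 ⇒ 3 + 2. C3–C4 and C9–C10 are cut, opening ring A. This is the key simplification: two achiral, readily available partners, with both ring-fusion centres set in one catalytic step. The demand is site, regio and face control on an unsymmetrical quinone.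

2 ⇒ 1. The O–Si bond is cut; the diene is the silyl enol ether of a commercial enone.

## Other disconnections considered

Alternative 1: The cut runs through C4–C9 and C1–C10 and opens both rings to the acyclic tigloyl trienone A2. The forward key step is an intramolecular Diels–Alder reaction (thermal or with Me2AlCl) giving the cis-fused bicycle A1.
- In favour: C9 and C10 both come from one (E)-alkene, so the cis relation of the two methyls follows from alkene geometry. Four contiguous centres (C1, C4, C9, C10) are set at once and the C1 oxygen arrives in place. On ring A this is better than the chosen plan, which spends three operations and a conformational argument on the C10 methyl.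
- Against: A2 must be made enantiopure with C5 and C6 already set, in a linear sequence of its own. Its alkoxydiene is acid-labile and its dienophile is trisubstituted. The ring-fusion outcome depends on one transition state with several variables. A1 carries a ketone at C8, where the target has CH2, and no carbonyl at C6, so a deoxygenation, an oxidation and an alkene hydrogenation follow.
- Comparison: structurally superior for ring A; the chosen plan is better for ring B, since the quinone delivers oxygen at C5 and C6 and a C8 oxygen that drives the transposition. Mechanistically, Alternative 1 puts all the risk in one step while the chosen plan spreads it. Step economy is similar or slightly worse once the synthesis of A2 is counted.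

Alternative 2: The cut is C9–C10 and C1–C2. The vinyl enone A4, activated at its carbonyl by a chiral oxazaborolidinium triflimide, acts as the diene toward the enol ether A5 and gives the enone A3.
- In favour: C9, C10 and C1 are set in one catalytic enantioselective step, the trans C10-methyl/C1-oxygen relation comes from the (E) geometry of A5, and only a benzyl group is carried. For ring A, and for the step count to ring A, this is better than the chosen plan.
- Against: A3 has its carbonyl at C5 and no oxygen at C6, so ring B needs a redox relay (C6 oxidation, then exchange of the oxidation levels of C5 and C6). The cis fusion must still be set by reducing the C3=C4 bond from the correct face. A4 is a cross-conjugated dienone prone to dimerisation, and regio and endo control for this inverse-demand mode are less well precedented than for quinone cycloadditions.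
- Comparison: equal in kind mechanistically (both are catalytic asymmetric [4+2] reactions), better for ring A, worse for ring B oxygenation and for the C4 centre. The overall step count should be about the same.

Alternative 3: The C9–C10 bond is made by a 1,2-shift. The mesylate A7, prepared from the enantiopure hydrindenedione A8, rearranges with Et3Al (semipinacol ring expansion) to the dione A6.
- In favour: the absolute configuration at C9 comes from a very dependable amino-acid-catalysed annulation, which is equal to or better than the chosen key step in certainty. The migration is stereospecific with inversion at C10, so the cis-dimethyl pair does not depend on any conformational bias, which is better than the chosen alkylation. A6 already holds the C1 ketone and the C6 carbonyl.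
- Against: A7 needs two extra stereocentres (carbinol and mesylate carbon) in a defined relation, and migration of the other ring bond or epoxide closure can compete. A6 lacks the C5 oxygen and has a C4=C5 double bond, so the 5-hydroxyl and the cis H-4 need an enone α-functionalisation and a face-selective reduction. Two ketones must also be told apart.
- Comparison: better for C9/C10, worse for C4/C5 and ring B; step economy is comparable (short to A6, long afterwards).

Key step: step 2

Remarks and assumptions (one line each):
- Locants C1–C13 are those used in "Structural features"; α is the face of the bicycle carrying the C9 methyl and H-4, β the opposite face.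
- A [4+2] adduct of a 2-silyloxybutadiene must have its enol ether double bond between C1 and C2, flanked by the two former diene termini; a C1=C10 enol ether cannot arise from this cycloaddition, so 4 is drawn with C1=C2.
- The 1,1'-bi-2-naphthol enantiomer is chosen to be the one that delivers the (4aR,8aS) adduct.
- The target is drawn as the open hydroxy ketone; its C6 hemiketal ring–chain tautomer is assumed to equilibrate with it.
- 3, 16 and 20 are taken as commercial.

## Steps

Step 1
Reactants: 1 but-3-en-2-one
Product: 2 2-(tert-butyldimethylsilyloxy)buta-1,3-diene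
Conditions: TBSOTf, Et3N, Et2O, 0 °C
Reagents that add atoms: tert-butyldimethylsilyl trifluoromethanesulfonate, CC(C)(C)[Si](C)(C)OS(=O)(=O)C(F)(F)F
Why: Soft enolisation: O-silylation of the enone by the silyl triflate and loss of a methyl proton to the amine give the 2-silyloxydiene, the standard silyl enol ether preparation of this diene class.

Step 2
Reactants: 3 2-methoxy-5-methyl-1,4-benzoquinone; 2 2-(tert-butyldimethylsilyloxy)buta-1,3-diene
Product: 4 (4aR,8aS)-6-(tert-butyldimethylsilyloxy)-2-methoxy-4a-methyl-4a,5,8,8a-tetrahydronaphthalene-1,4-dione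
Conditions: 1,1'-bi-2-naphthol (11 mol %, enantiomer giving the drawn configuration), TiCl2(OiPr)2 (10 mol %), 4 Å MS, CH2Cl2, −40 → −20 °C
Reagents that add atoms: none
Why: This is a Lewis acid catalysed normal-demand Diels–Alder reaction of a quinone, the closest known class being chiral Lewis acid catalysed cycloadditions of 2-alkoxy-5-alkyl-1,4-benzoquinones with 2-silyloxydienes. Two-point binding of the binaphtholate–TiCl2 unit (tetravalent titanium) to the methoxy oxygen and the neighbouring carbonyl oxygen of 3 activates only that carbonyl, so its conjugated, methyl-bearing C=C is the dienophile and the methyl-bearing carbon (future C9) is the electrophilic β-terminus, while the methoxy-substituted C=C is a deactivated vinylogous ester and stays untouched. The nucleophilic CH2 terminus of 2 (the one attached to the silyloxy carbon, future C10) bonds to C9 in an asynchronous but concerted [4+2] transition state and the vinyl terminus (future C3) bonds to C4, which places the silyloxy carbon at C1. Ring A is closed by this single suprafacial (4+2) cycloaddition, both ring bonds (C9–C10 and C3–C4) forming on the same face of the quinone. C9 and C4 are therefore cis by mechanism, and their absolute configuration is set by the binaphthyl ligand, which blocks one face of the chelated quinone. Because 2 has no terminal substituents, the endo or exo mode is stereochemically silent; the step needs only site and regioselectivity, secured by the chelate, and face selectivity, secured by the ligand. The enol ether of the adduct lies between C1 and C2, and the later steps are planned on that basis. The tert-butyldimethylsilyl enol ether should survive the mild Lewis acid at low temperature.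

Step 3
Reactants: 4 (4aR,8aS)-6-(tert-butyldimethylsilyloxy)-2-methoxy-4a-methyl-4a,5,8,8a-tetrahydronaphthalene-1,4-dione
Product: 5 cis-fused 7-(tert-butyldimethylsilyloxy)-4-hydroxy-3-methoxy-8a-methyl-4a,5,8,8a-tetrahydronaphthalen-1(4H)-one with the hydroxyl β (5β-OH in target locants)
Conditions: NaBH4, CeCl3·7H2O, MeOH–CH2Cl2, −78 °C
Reagents that add atoms: none
Why: Luche 1,2-reduction: C5 is the more electrophilic and less hindered carbonyl, whereas C8 is a vinylogous ester carbonyl beside the quaternary C9. Hydride enters from the convex α-face of the cis-fused bicycle, so the new hydroxyl is β, the opposite of what the target needs; this is accepted on purpose, because the β-oxygen steers steps 6 and 8 and is corrected in step 9. After this step C4 is no longer α to a carbonyl, so the ring fusion can no longer epimerise.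

Step 4
Reactants: 5 cis-fused 7-(tert-butyldimethylsilyloxy)-4-hydroxy-3-methoxy-8a-methyl-4a,5,8,8a-tetrahydronaphthalen-1(4H)-one (5β-OH)
Product: 6 cis-fused 7-(tert-butyldimethylsilyloxy)-3-methoxy-8a-methyl-4-(triisopropylsilyloxy)-4a,5,8,8a-tetrahydronaphthalen-1(4H)-one (5β-OSi in target locants)
Conditions: TIPSOTf, 2,6-lutidine, CH2Cl2, 0 °C
Reagents that add atoms: triisopropylsilyl trifluoromethanesulfonate, CC(C)[Si](C(C)C)(C(C)C)OS(=O)(=O)C(F)(F)F
Why: Silyl triflate silylation of a hindered secondary alcohol; the bulky ether is inert to the bases, hydrides and dilute acid used later. Being equatorial on ring B, it holds the bicycle in the conformer in which C8 is axial on ring A.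

Step 5
Reactants: 6 cis-fused 7-(tert-butyldimethylsilyloxy)-3-methoxy-8a-methyl-4-(triisopropylsilyloxy)-4a,5,8,8a-tetrahydronaphthalen-1(4H)-one
Product: 7 cis-fused 3-methoxy-8a-methyl-4-(triisopropylsilyloxy)-4,4a,8,8a-tetrahydronaphthalene-1,7-dione (target locants: C1=O and C2=C3 with 5β-OSi)
Conditions: Pd(OAc)2 (1.1 equiv), MeCN, 40 °C
Reagents that add atoms: none
Why: Saegusa–Ito oxidation: the silyl enol ether gives a palladium enolate (divalent palladium) at C2, and β-hydride loss from C3 gives the C2=C3 enone. In this enone the only enolisable α-carbon of the C1 ketone is C10, which turns the C1=C2 position of the enol ether into the regiocontrol element.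

Step 6
Reactants: 7 cis-fused 3-methoxy-8a-methyl-4-(triisopropylsilyloxy)-4,4a,8,8a-tetrahydronaphthalene-1,7-dione
Product: 9 cis-fused 3-methoxy-8,8a-dimethyl-4-(triisopropylsilyloxy)-4,4a,8,8a-tetrahydronaphthalene-1,7-dione with the two methyls cis (10α-CH3), via lithium dienolate 8 (not isolated)
Conditions: LiN(i-Pr)2 (1.05 equiv), THF, −78 °C; MeI, −78 → −40 °C
Reagents that add atoms: iodomethane, CI
Why: Kinetic α'-deprotonation of a cyclohexenone gives the cross-conjugated dienolate, which can be alkylated only at C10 (C2 is vinylic, and ring B cannot enolise toward the quaternary C9). With C8 pseudo-axial on ring A, iodomethane approaches anti to it from the convex α-face, so the new methyl is cis to the C9 methyl (axial enolate alkylation). A cold quench keeps this kinetically set centre from equilibrating.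

Step 7
Reactants: 9 cis-fused 3-methoxy-8,8a-dimethyl-4-(triisopropylsilyloxy)-4,4a,8,8a-tetrahydronaphthalene-1,7-dione
Product: 10 cis-fused 3-methoxy-8,8a-dimethyl-4-(triisopropylsilyloxy)-4,4a,5,6,8,8a-hexahydronaphthalene-1,7-dione
Conditions: H2 (1 atm), 10% Pd/C, EtOAc, 23 °C
Reagents that add atoms: none
Why: Heterogeneous hydrogenation saturates the disubstituted C2=C3 enone bond; the donor-substituted, trisubstituted C6=C7 bond of the vinylogous ester is much less reactive. The neutral medium leaves the epimerisable C10 centre alone.

Step 8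
Reactants: 10 cis-fused 3-methoxy-8,8a-dimethyl-4-(triisopropylsilyloxy)-4,4a,5,6,8,8a-hexahydronaphthalene-1,7-dione
Product: 13 cis-fused 6-hydroxy-4a,5-dimethyl-1-(triisopropylsilyloxy)-4a,5,6,7,8,8a-hexahydronaphthalen-2(1H)-one (target locants: 1β-OH and 10α-CH3 and 5β-OSi with C6=O and C7=C8), via lithium C1-alkoxide 11 (not isolated), via C1,C8-diol 12 (not isolated)
Conditions: LiBH(s-Bu)3, THF, −78 °C; i-Bu2AlH, −78 → −40 °C; 1 M HCl, THF, 0 °C
Reagents that add atoms: water, O
Why: The bulky borohydride reduces only the C1 ketone, entering from the convex α-face (equatorial attack, anti to the axial C8), which gives the 1β-alcohol trans to the C10 methyl. The aluminium hydride then reduces the vinylogous ester carbonyl at C8, and aqueous acid completes the Stork–Danheiser transposition: loss of the C8 oxygen, attack of water at C6 and loss of methanol give the C6 ketone with the C7=C8 bond.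

Step 9
Reactants: 13 cis-fused 6-hydroxy-4a,5-dimethyl-1-(triisopropylsilyloxy)-4a,5,6,7,8,8a-hexahydronaphthalen-2(1H)-one (5β-OSi)
Product: 15 cis-fused 6-hydroxy-4a,5-dimethyl-1-(triisopropylsilyloxy)octahydronaphthalen-2(1H)-one with the silyloxy group α (5α-OSi in target locants), via 5β-silyloxy saturated ketone 14 (not isolated)
Conditions: H2 (1 atm), 10% Pd/C, MeOH, 23 °C; filter; NaOMe (0.5 equiv), 23 → 40 °C
Reagents that add atoms: none
Why: Hydrogenation removes the C7=C8 bond, and methoxide then equilibrates C5 through the C5–C6 enolate. The C1 oxygen and the C10 methyl are both equatorial only in the conformer with the C9 methyl axial on ring A, where a 5β-silyloxy group would be syn-axial to C10; the equilibrium should therefore lie far on the side of the 5α epimer, in which all three substituents are equatorial.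

Step 10
Reactants: 15 cis-fused 6-hydroxy-4a,5-dimethyl-1-(triisopropylsilyloxy)octahydronaphthalen-2(1H)-one (5α-OSi); 16 1-(tert-butyldimethylsilyloxy)propan-2-one
Product: 19 3,4a,5-trimethyl-9-(triisopropylsilyloxy)-4,4a,5,6,7,8,8a,9-octahydronaphtho[2,3-b]furan-6-ol (target locants: 1β-OH and 5α-OSi with the furan O–C6=C7–C11(CH3)=C12), via dilithium alkoxide enolate 17 (not isolated), via aldol adduct 18 (not isolated)
Conditions: LiN(i-Pr)2 (2.2 equiv), THF, −78 °C; 16, −78 °C; AcOH quench; then camphorsulfonic acid (0.2 equiv), MeOH–CH2Cl2, 0 → 23 °C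
Reagents that add atoms: none
Why: Two equivalents of amide base give the C1 alkoxide and the kinetic C6–C7 enolate (C5 bears the bulky silyloxy group and is deprotonated more slowly), and aldol addition to the α-silyloxy ketone forms C7–C11. Acid then removes the primary silyl group, the C12 hydroxyl closes on C6, and two dehydrations aromatise the ring to the 3-methylfuran (aldol/cyclodehydration furan annulation of the Paal–Knorr type). The furan locks C12 cis to the C6 oxygen and masks the sensitive hydroxy enone; the secondary triisopropylsilyl ether should survive.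

Step 11
Reactants: 20 (E)-non-3-en-2-one
Product: 21 (2E,4E)-N-methoxy-N,3-dimethylnona-2,4-dienamide
Conditions: (EtO)2P(O)CH2C(O)N(OMe)Me, NaH, THF, 0 → 50 °C
Reagents that add atoms: diethyl [2-[methoxy(methyl)amino]-2-oxoethyl]phosphonate, CCOP(=O)(CC(=O)N(C)OC)OCC
Why: Horner–Wadsworth–Emmons olefination of a methyl ketone with a stabilised phosphonate anion; the (2E) isomer should predominate (amide trans to the larger alkenyl group), and the minor (2Z) isomer is removed by chromatography.

Step 12
Reactants: 21 (2E,4E)-N-methoxy-N,3-dimethylnona-2,4-dienamide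
Product: 22 (2E,4E)-3-methylnona-2,4-dienal
Conditions: i-Bu2AlH, THF, −78 °C; aq. sodium potassium tartrate
Reagents that add atoms: none
Why: The N-methoxy-N-methylamide is reduced to a stable chelated aluminium hemiaminal that releases the aldehyde only on work-up, so over-reduction and conjugate reduction are avoided.

Step 13
Reactants: 22 (2E,4E)-3-methylnona-2,4-dienal
Product: 23 ethyl (2E,4E,6E)-5-methyldodeca-2,4,6-trienoate
Conditions: (EtO)2P(O)CH2CO2Et, NaH, THF, 0 → 23 °C
Reagents that add atoms: triethyl phosphonoacetate, CCOC(=O)CP(=O)(OCC)OCC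
Why: Horner–Wadsworth–Emmons olefination of an aldehyde with a stabilised phosphonate is reliably (E)-selective, and the low temperature leaves the existing double bonds unchanged.

Step 14
Reactants: 23 ethyl (2E,4E,6E)-5-methyldodeca-2,4,6-trienoate
Product: 24 (2E,4E,6E)-5-methyldodeca-2,4,6-trienoic acid
Conditions: LiOH, THF–MeOH–H2O, 23 °C; then 1 M HCl to pH 3
Reagents that add atoms: lithium hydroxide, [Li+].[OH-]
Why: Saponification of an unhindered conjugated ester; hydroxide at room temperature should not isomerise the triene.

Step 15
Reactants: 19 3,4a,5-trimethyl-9-(triisopropylsilyloxy)-4,4a,5,6,7,8,8a,9-octahydronaphtho[2,3-b]furan-6-ol; 24 (2E,4E,6E)-5-methyldodeca-2,4,6-trienoic acid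
Product: 25 3,4a,5-trimethyl-9-(triisopropylsilyloxy)-4,4a,5,6,7,8,8a,9-octahydronaphtho[2,3-b]furan-6-yl (2E,4E,6E)-5-methyldodeca-2,4,6-trienoate
Conditions: EDC·HCl, DMAP, CH2Cl2, 0 → 23 °C
Reagents that add atoms: none
Why: Steglich esterification: the C1 hydroxyl is the only free hydroxyl of 19, so no site selectivity is needed. Carbodiimide activation with DMAP at or below room temperature should not isomerise the trienoate, and the furan tolerates these weakly basic conditions.

Step 16
Reactants: 25 3,4a,5-trimethyl-9-(triisopropylsilyloxy)-4,4a,5,6,7,8,8a,9-octahydronaphtho[2,3-b]furan-6-yl (2E,4E,6E)-5-methyldodeca-2,4,6-trienoate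
Product: 28 5-O-triisopropylsilyl ether of the target (C6=O with the C12 hydroxymethyl cis to it across C7=C11), via furan endoperoxide 26 (not isolated), via (Z)-keto aldehyde 27 (not isolated)
Conditions: O2, hν (visible), 5,10,15,20-tetraphenylporphyrin (cat.), CH2Cl2, −78 °C; Me2S, −78 → −40 °C; NaBH4, MeOH, −78 °C; pH 7 buffer
Reagents that add atoms: dioxygen, O=O
Why: Singlet oxygen adds [4+2] across the electron-rich 2,3-dialkylfuran far faster than it reacts with the ester-conjugated triene, and dimethyl sulfide reduces the endoperoxide to the (Z)-keto aldehyde, whose geometry is inherited from the ring. Borohydride at −78 °C reduces the aldehyde much faster than the hindered enone ketone on the fully substituted alkene or the ester, giving the C12 alcohol cis to C6=O. The C5 oxygen stays silylated so that it cannot trap the aldehyde as a pyranone hemiacetal.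

Step 17
Reactants: 28 5-O-triisopropylsilyl ether of the target
Product: 29 (1R,2R,4aS,5R,8aR)-5-hydroxy-7-[(Z)-1-hydroxypropan-2-ylidene]-1,8a-dimethyl-6-oxodecahydronaphthalen-2-yl (2E,4E,6E)-5-methyldodeca-2,4,6-trienoate (CNP0226738.1)
Conditions: Bu4NF, AcOH (1:1), THF, 0 → 23 °C
Reagents that add atoms: none
Why: Fluoride cleaves the silyl ether, which is activated by the neighbouring ketone. Buffering with acetic acid keeps the medium near neutral, so the (Z)-γ-hydroxy enone should not cyclodehydrate to the furan, the alkylidene bond should not migrate, and C5 (already in its favoured configuration) should not epimerise.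

## Compound list

1 | but-3-en-2-one | CC(=O)C=C | starting material
2 | 2-(tert-butyldimethylsilyloxy)buta-1,3-diene | C=CC(=C)O[Si](C)(C)C(C)(C)C | intermediate
3 | 2-methoxy-5-methyl-1,4-benzoquinone | COC1=CC(=O)C(C)=CC1=O | starting material
4 | (4aR,8aS)-6-(tert-butyldimethylsilyloxy)-2-methoxy-4a-methyl-4a,5,8,8a-tetrahydronaphthalene-1,4-dione (cis-fused; enol ether at C1=C2 in target locants) | CC(C)(C)[Si](C)(C)OC1=CC[C@@H]2C(=O)C(OC)=CC(=O)[C@]2(C)C1 | intermediate
5 | cis-fused 7-(tert-butyldimethylsilyloxy)-4-hydroxy-3-methoxy-8a-methyl-4a,5,8,8a-tetrahydronaphthalen-1(4H)-one, hydroxyl β (5β-OH, 4α-H, 9α-CH3) | CC(C)(C)[Si](C)(C)OC1=CC[C@@H]2[C@H](O)C(OC)=CC(=O)[C@]2(C)C1 | intermediate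
6 | 5β-triisopropylsilyl ether of 5 | CC(C)(C)[Si](C)(C)OC1=CC[C@@H]2[C@H](O[Si](C(C)C)(C(C)C)C(C)C)C(OC)=CC(=O)[C@]2(C)C1 | intermediate
7 | cis-fused 3-methoxy-8a-methyl-4-(triisopropylsilyloxy)-4,4a,8,8a-tetrahydronaphthalene-1,7-dione (C1=O, C2=C3, 5β-OSi, C6(OMe)=C7, C8=O) | O=C1C=C[C@@H]2[C@H](O[Si](C(C)C)(C(C)C)C(C)C)C(OC)=CC(=O)[C@]2(C)C1 | intermediate
8 | lithium cross-conjugated dienolate of 7 (C10=C1(OLi)–C2=C3) | [Li+].[O-]C1=C[C@@]2(C)C(=O)C=C(OC)[C@@H](O[Si](C(C)C)(C(C)C)C(C)C)[C@H]2C=C1 | intermediate
9 | cis-fused 3-methoxy-8,8a-dimethyl-4-(triisopropylsilyloxy)-4,4a,8,8a-tetrahydronaphthalene-1,7-dione, methyls cis (10α-CH3) | O=C1C=C[C@@H]2[C@H](O[Si](C(C)C)(C(C)C)C(C)C)C(OC)=CC(=O)[C@]2(C)[C@H]1C | intermediate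
10 | cis-fused 3-methoxy-8,8a-dimethyl-4-(triisopropylsilyloxy)-4,4a,5,6,8,8a-hexahydronaphthalene-1,7-dione | O=C1CC[C@@H]2[C@H](O[Si](C(C)C)(C(C)C)C(C)C)C(OC)=CC(=O)[C@]2(C)[C@H]1C | intermediate
11 | lithium alkoxide of the 1β-alcohol from 10 (C8 ketone intact) | [Li+].[O-][C@@H]1CC[C@@H]2[C@H](O[Si](C(C)C)(C(C)C)C(C)C)C(OC)=CC(=O)[C@]2(C)[C@H]1C | intermediate
12 | 1β,8-diol with the C6 enol ether (shown as the free diol; C8 configuration undefined) | O[C@@H]1CC[C@@H]2[C@H](O[Si](C(C)C)(C(C)C)C(C)C)C(OC)=CC(O)[C@]2(C)[C@H]1C | intermediate
13 | cis-fused 6-hydroxy-4a,5-dimethyl-1-(triisopropylsilyloxy)-4a,5,6,7,8,8a-hexahydronaphthalen-2(1H)-one (1β-OH, 10α-CH3, 5β-OSi, C6=O, C7=C8) | O[C@@H]1CC[C@@H]2[C@H](O[Si](C(C)C)(C(C)C)C(C)C)C(=O)C=C[C@]2(C)[C@H]1C | intermediate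
14 | cis-fused 6-hydroxy-4a,5-dimethyl-1-(triisopropylsilyloxy)octahydronaphthalen-2(1H)-one, 5β-OSi | O[C@@H]1CC[C@@H]2[C@H](O[Si](C(C)C)(C(C)C)C(C)C)C(=O)CC[C@]2(C)[C@H]1C | intermediate
15 | cis-fused 6-hydroxy-4a,5-dimethyl-1-(triisopropylsilyloxy)octahydronaphthalen-2(1H)-one, 5α-OSi | O[C@@H]1CC[C@@H]2[C@@H](O[Si](C(C)C)(C(C)C)C(C)C)C(=O)CC[C@]2(C)[C@H]1C | intermediate
16 | 1-(tert-butyldimethylsilyloxy)propan-2-one | CC(=O)CO[Si](C)(C)C(C)(C)C | starting material
17 | dilithium C1-alkoxide/C6–C7 enolate of 15 | [Li+].[Li+].[O-][C@@H]1CC[C@@H]2[C@@H](O[Si](C(C)C)(C(C)C)C(C)C)C([O-])=CC[C@]2(C)[C@H]1C | intermediate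
18 | aldol adduct of 15 and 16 at C7 (tertiary C11 carbinol; diastereomers at C7 and C11) | O[C@@H]1CC[C@@H]2[C@@H](O[Si](C(C)C)(C(C)C)C(C)C)C(=O)C(C(C)(O)CO[Si](C)(C)C(C)(C)C)C[C@]2(C)[C@H]1C | intermediate
19 | 3,4a,5-trimethyl-9-(triisopropylsilyloxy)-4,4a,5,6,7,8,8a,9-octahydronaphtho[2,3-b]furan-6-ol (1β-OH, 10α-CH3, 9α-CH3, 4α-H, 5α-OSi) | O[C@@H]1CC[C@@H]2[C@@H](O[Si](C(C)C)(C(C)C)C(C)C)c3occ(C)c3C[C@]2(C)[C@H]1C | intermediate
20 | (E)-non-3-en-2-one | CCCCC/C=C/C(C)=O | starting material
21 | (2E,4E)-N-methoxy-N,3-dimethylnona-2,4-dienamide | CCCCC/C=C/C(C)=C/C(=O)N(C)OC | intermediate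
22 | (2E,4E)-3-methylnona-2,4-dienal | CCCCC/C=C/C(C)=C/C=O | intermediate
23 | ethyl (2E,4E,6E)-5-methyldodeca-2,4,6-trienoate | CCCCC/C=C/C(C)=C/C=C/C(=O)OCC | intermediate
24 | (2E,4E,6E)-5-methyldodeca-2,4,6-trienoic acid | CCCCC/C=C/C(C)=C/C=C/C(=O)O | intermediate
25 | (2E,4E,6E)-5-methyldodeca-2,4,6-trienoate of 19 at the C1 oxygen | CCCCC/C=C/C(C)=C/C=C/C(=O)O[C@@H]1CC[C@@H]2[C@@H](O[Si](C(C)C)(C(C)C)C(C)C)c3occ(C)c3C[C@]2(C)[C@H]1C | intermediate
26 | C6,C12-endoperoxide of 25 (bridgehead configuration undefined) | CCCCC/C=C/C(C)=C/C=C/C(=O)O[C@@H]1CC[C@@H]2[C@@H](O[Si](C(C)C)(C(C)C)C(C)C)C34OC(OO3)C(C)=C4C[C@]2(C)[C@H]1C | intermediate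
27 | (Z)-keto aldehyde (C6=O and C12H=O cis across C7=C11), 5α-OSi | CCCCC/C=C/C(C)=C/C=C/C(=O)O[C@@H]1CC[C@@H]2[C@@H](O[Si](C(C)C)(C(C)C)C(C)C)C(=O)/C(=C(/C)C=O)C[C@]2(C)[C@H]1C | intermediate
28 | 5-O-triisopropylsilyl ether of the target | CCCCC/C=C/C(C)=C/C=C/C(=O)O[C@@H]1CC[C@@H]2[C@@H](O[Si](C(C)C)(C(C)C)C(C)C)C(=O)/C(=C(/C)CO)C[C@]2(C)[C@H]1C | intermediate
29 | (1R,2R,4aS,5R,8aR)-5-hydroxy-7-[(Z)-1-hydroxypropan-2-ylidene]-1,8a-dimethyl-6-oxodecahydronaphthalen-2-yl (2E,4E,6E)-5-methyldodeca-2,4,6-trienoate | CCCCC/C=C/C(C)=C/C=C/C(=O)O[C@@H]1CC[C@@H]2[C@@H](O)C(=O)/C(=C(/C)CO)C[C@]2(C)[C@H]1C | target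

## Step count and least certain steps

Total step count: 17. Longest linear sequence: 13 steps (steps 1–10 and 15–17, from but-3-en-2-one); the acid branch (steps 11–14) has 4 steps.

Step 2 (key step). The most likely failures are low reactivity and loss of regio- or face control: the reacting quinone carbon carries a methyl group and 2 is only a moderately reactive diene. A non-chelated pathway that activates the other carbonyl would reverse the orientation, and the titanium Lewis acid may cleave the silyl enol ether. The fallback sets out from compound 3 and uses a more nucleophilic diene, (E)-1-methoxy-3-(tert-butyldimethylsilyloxy)buta-1,3-diene F1, made from (E)-4-methoxybut-3-en-2-one with TBSOTf and Et3N. Under the same chelating catalyst at lower temperature it should give the 8-methoxy cycloadduct F2. Luche reduction then gives the 5β-alcohol F3, and dilute aqueous HCl unmasks the ring A enone by enol ether hydrolysis and β-elimination of methanol, giving the 5β-hydroxy enone F4. Silylation with TIPSOTf and 2,6-lutidine rejoins the route at compound 7 and makes step 5 unnecessary.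

Step 6. The most likely failures are poor face selectivity and loss of the kinetic configuration at C10. The α-face preference rests on the 5β-silyloxy group holding C8 axial on ring A, and the axial methyl is not the thermodynamic epimer while C1 is a ketone, so proton exchange during the alkylation would erode it. The fallback sets out from compound 7 and relays C10 from the C1 hydroxyl. LiN(i-Pr)2 and dimethyl(methylidene)ammonium iodide give the C10 aminomethyl ketone F5, and MeI followed by NaHCO3 gives the cross-conjugated C10-methylene dienone F6. Luche reduction gives the 1β-dienol F7. Hydroxyl-directed hydrogenation with [Ir(cod)(PCy3)(py)]PF6 and H2 adds hydrogen to C10 (and to C2=C3) on the face of the C1 hydroxyl, so the methyl ends trans to the C1 oxygen whatever the ring conformation, giving the saturated 1β-alcohol F8. F8 enters step 8 at the i-Bu2AlH stage and rejoins the route at compound 13.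

Step 8. The most likely failure is poor face selectivity in the C1 reduction: the axial C10 methyl beside the carbonyl partly hinders the equatorial approach that the axial C8 otherwise enforces. Incomplete reduction of the hindered C8 carbonyl is also possible. The fallback sets out from compound 10. If the 1α-hydroxy enone F9 predominates, Mitsunobu inversion with 4-nitrobenzoic acid, PPh3 and diisopropyl azodicarboxylate gives the 1β-(4-nitrobenzoate) F10, and methanolysis with K2CO3 in MeOH returns compound 13.

Step 9. The most likely failures are incomplete or misdirected equilibration: migration of the silyl group between the C5 and C6 oxygens in the enolate, or an equilibrium less one-sided than the conformational analysis predicts. The fallback sets out from compound 14 and replaces enolate equilibration by an SN2 inversion at the furan stage. Steps 10 and 15 are run on the 5β series to give the 5β-silyloxy furan alcohol F11 and its trienoate F12. Bu4NF frees the 5β furfuryl-type alcohol F13, and Mitsunobu reaction with chloroacetic acid at this activated position gives the 5α-chloroacetate F14. Thiourea and NaHCO3 in EtOH remove the chloroacetate selectively to give the 5α-alcohol F15, and TIPSOTf with 2,6-lutidine rejoins the route at compound 25.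

Step 16. The most likely failures are loss of chemoselectivity and isomerisation: competing addition of singlet oxygen to the triene, sensitised E/Z scrambling of the trienoate, or partial reduction of the C6 ketone along with the aldehyde. The fallback sets out from compound 19 and opens the furan before the acid is attached. The same photooxygenation, Me2S reduction and low-temperature NaBH4 reduction give the C1,C12-diol F16. Selective silylation of the primary allylic hydroxyl (TBSCl, imidazole, −20 °C) gives the C12 silyl ether F17, and Steglich esterification with 24 gives the bis-silyl ester F18. Bu4NF buffered with AcOH removes both silyl groups and rejoins the route at compound 29.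

## Further compounds

F1 | step 2 | (E)-1-methoxy-3-(tert-butyldimethylsilyloxy)buta-1,3-diene | CO/C=C/C(=C)O[Si](C)(C)C(C)(C)C
F2 | step 2 | cis-fused 6-(tert-butyldimethylsilyloxy)-2,8-dimethoxy-4a-methyl-4a,5,8,8a-tetrahydronaphthalene-1,4-dione (C8 methoxy configuration immaterial) | CC(C)(C)[Si](C)(C)OC1=CC(OC)[C@@H]2C(=O)C(OC)=CC(=O)[C@]2(C)C1
F3 | step 2 | 5β-alcohol of F2 (target locant C5) | CC(C)(C)[Si](C)(C)OC1=CC(OC)[C@@H]2[C@H](O)C(OC)=CC(=O)[C@]2(C)C1
F4 | step 2 | cis-fused 4-hydroxy-3-methoxy-8a-methyl-4,4a,8,8a-tetrahydronaphthalene-1,7-dione (5β-OH; C1=O, C2=C3 in target locants) | O=C1C=C[C@@H]2[C@H](O)C(OC)=CC(=O)[C@]2(C)C1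
F5 | step 6 | C10-(dimethylaminomethyl) derivative of 7 | O=C1C=C[C@@H]2[C@H](O[Si](C(C)C)(C(C)C)C(C)C)C(OC)=CC(=O)[C@]2(C)C1CN(C)C
F6 | step 6 | C10-methylene dienone from 7 | O=C1C=C[C@@H]2[C@H](O[Si](C(C)C)(C(C)C)C(C)C)C(OC)=CC(=O)[C@]2(C)C1=C
F7 | step 6 | 1β-dienol from F6 | O[C@@H]1C=C[C@@H]2[C@H](O[Si](C(C)C)(C(C)C)C(C)C)C(OC)=CC(=O)[C@]2(C)C1=C
F8 | step 6 | saturated 1β-alcohol with 10α-methyl (free alcohol of 11) | O[C@@H]1CC[C@@H]2[C@H](O[Si](C(C)C)(C(C)C)C(C)C)C(OC)=CC(=O)[C@]2(C)[C@H]1C
F9 | step 8 | 1α-epimer of 13 | O[C@H]1CC[C@@H]2[C@H](O[Si](C(C)C)(C(C)C)C(C)C)C(=O)C=C[C@]2(C)[C@H]1C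
F10 | step 8 | 1β-(4-nitrobenzoate) of 13 | O=C(O[C@@H]1CC[C@@H]2[C@H](O[Si](C(C)C)(C(C)C)C(C)C)C(=O)C=C[C@]2(C)[C@H]1C)c1ccc(cc1)[N+](=O)[O-]
F11 | step 9 | 5β-epimer of 19 | O[C@@H]1CC[C@@H]2[C@H](O[Si](C(C)C)(C(C)C)C(C)C)c3occ(C)c3C[C@]2(C)[C@H]1C
F12 | step 9 | 5β-epimer of 25 | CCCCC/C=C/C(C)=C/C=C/C(=O)O[C@@H]1CC[C@@H]2[C@H](O[Si](C(C)C)(C(C)C)C(C)C)c3occ(C)c3C[C@]2(C)[C@H]1C
F13 | step 9 | 5β-hydroxy furan trienoate | CCCCC/C=C/C(C)=C/C=C/C(=O)O[C@@H]1CC[C@@H]2[C@H](O)c3occ(C)c3C[C@]2(C)[C@H]1C
F14 | step 9 | 5α-chloroacetate of the furan trienoate | CCCCC/C=C/C(C)=C/C=C/C(=O)O[C@@H]1CC[C@@H]2[C@@H](OC(=O)CCl)c3occ(C)c3C[C@]2(C)[C@H]1C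
F15 | step 9 | 5α-hydroxy furan trienoate | CCCCC/C=C/C(C)=C/C=C/C(=O)O[C@@H]1CC[C@@H]2[C@@H](O)c3occ(C)c3C[C@]2(C)[C@H]1C
F16 | step 16 | 1β,12-diol with C6 ketone, (Z)-alkylidene and 5α-OSi | O[C@@H]1CC[C@@H]2[C@@H](O[Si](C(C)C)(C(C)C)C(C)C)C(=O)/C(=C(/C)CO)C[C@]2(C)[C@H]1C
F17 | step 16 | 12-O-tert-butyldimethylsilyl ether of F16 | O[C@@H]1CC[C@@H]2[C@@H](O[Si](C(C)C)(C(C)C)C(C)C)C(=O)/C(=C(/C)CO[Si](C)(C)C(C)(C)C)C[C@]2(C)[C@H]1C
F18 | step 16 | 5,12-bis-silyl ether of the target | CCCCC/C=C/C(C)=C/C=C/C(=O)O[C@@H]1CC[C@@H]2[C@@H](O[Si](C(C)C)(C(C)C)C(C)C)C(=O)/C(=C(/C)CO[Si](C)(C)C(C)(C)C)C[C@]2(C)[C@H]1C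
A1 | alternative 1 | cis-fused 7-(benzyloxy)-4-(tert-butyldimethylsilyloxy)-8,8a-dimethyl-3-(triethylsilyloxy)-3,4,4a,7,8,8a-hexahydronaphthalen-1(2H)-one (configuration as drawn) | C(c1ccccc1)O[C@@H]2C=C[C@@H]3[C@@H](O[Si](C)(C)C(C)(C)C)[C@@H](O[Si](CC)(CC)CC)CC(=O)[C@]3(C)[C@H]2C
A2 | alternative 1 | (2E,8E,10E)-11-(benzyloxy)-7-(tert-butyldimethylsilyloxy)-3-methyl-6-(triethylsilyloxy)undeca-2,8,10-trien-4-one (configuration as drawn) | C(c1ccccc1)O/C=C/C=C/[C@@H](O[Si](C)(C)C(C)(C)C)[C@@H](O[Si](CC)(CC)CC)CC(=O)/C(C)=C/C
A3 | alternative 2 | 6-(benzyloxy)-4a,5-dimethyl-3,4,4a,5,6,7-hexahydronaphthalen-1(2H)-one (configuration as drawn) | C(c1ccccc1)O[C@@H]2CC=C3C(=O)CCC[C@]3(C)[C@H]2C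
A4 | alternative 2 | 3-methyl-2-vinylcyclohex-2-en-1-one | CC1=C(C=C)C(=O)CCC1
A5 | alternative 2 | (E)-benzyl prop-1-enyl ether | C/C=C/OCc1ccccc1
A6 | alternative 3 | cis-1,8a-dimethyl-1,3,4,7,8,8a-hexahydronaphthalene-2,6-dione (configuration as drawn) | O=C1CCC2=CC(=O)CC[C@]2(C)[C@H]1C
A7 | alternative 3 | 1-(1-hydroxy-7a-methyl-5-oxo-2,3,5,6,7,7a-hexahydro-1H-inden-1-yl)ethyl methanesulfonate (carbinol configuration undefined) | C[C@@H](OS(C)(=O)=O)C3(O)CCC2=CC(=O)CC[C@@]23C
A8 | alternative 3 | (7aS)-7a-methyl-2,3,7,7a-tetrahydro-1H-indene-1,5(6H)-dione (as drawn) | O=C1CCC2=CC(=O)CC[C@@]21C
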